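**Plan**
1. Retrosynthetic cuts: first the C1–C10 epoxide oxygen and the C9 acetate/carbinol (back to a C9 enone). Then the ten-membered carbocycle is contracted to a nine-membered one by folding C4 back onto a C3–C5 bond as a cyclopropane. Then C9–C10, C1=C10, C7–C8, C7=C11 and C3=C5.
2. Enabling feature: C3(OAc)–C4(CH3)=C5 is an (E)-2-methylallyl acetate inside the ten-membered ring. It is the direct product of silver-assisted disrotatory opening of an exo-bromo-endo-methylcyclopropane fused to a nine-membered ring (bicyclo[7.1.0]decane), which inserts C4 between C3 and C5.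
3. Forward order: Z-alkene chain → cyclopropane → butenolide/γ-lactone → nine-membered carbocycle (C9–C10 closure) → ten-membered carbocycle (ring expansion) → epoxide.
4. Stereochemistry: C6 from (S)-glyceraldehyde acetonide; cyclopropane face by allylic 1,3-strain; C7 anti to C6 in the conjugate addition; C11 by kinetic protonation; C3 and the E alkene by the stereoelectronics of the ring opening; C9 by CBS reduction; epoxide face by the C9 hydroxyl.

Key step: step 16

Remark on numbering: atoms are called C1–C15 as in germacranolides (C1/C10 epoxide carbons, C3 and C9 acetoxy carbons, C4=C5 alkene, C6 lactone O-carbon, C7, C11 methyl-bearing lactone carbon, C12 lactone C=O; C13, C14, C15 are the methyls on C11, C10, C4).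
Assumption: (S)-2,2-dimethyl-1,3-dioxolane-4-carbaldehyde is taken as purchased (it is also one oxidation away from commercial (R)-solketal).

**Route**

Step 1
Reactants: 1 (S)-2,2-dimethyl-1,3-dioxolane-4-carbaldehyde; 2 [2-(1,3-dioxan-2-yl)ethyl]triphenylphosphonium bromide
Product: 4 (R)-4-[(Z)-3-(1,3-dioxan-2-yl)prop-1-enyl]-2,2-dimethyl-1,3-dioxolane, via phosphorus ylide 3 (not isolated)
Conditions: 2, NaN(SiMe3)2, THF, 0 °C; then 1, −78 °C to rt
Reagents that add atoms: none
Why: Wittig olefination of an α-alkoxy aldehyde with a non-stabilised ylide under salt-free conditions should give the Z alkene (C3=C5) under kinetic control, and the C6 stereocentre of the aldehyde is not touched.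

Step 2
Reactants: 4 (R)-4-[(Z)-3-(1,3-dioxan-2-yl)prop-1-enyl]-2,2-dimethyl-1,3-dioxolane
Product: 5 (R)-4-[2,2-dibromo-3-(1,3-dioxan-2-ylmethyl)cyclopropyl]-2,2-dimethyl-1,3-dioxolane (side chains cis; CBr2 on the alkene face anti to the dioxolane C4–C5 bond)
Conditions: CHBr3, KOtBu, pentane, −10 °C to rt
Reagents that add atoms: bromoform, BrC(Br)Br
Why: Dibromocarbene cycloaddition is stereospecific (cis alkene to cis cyclopropane) and should attack the Z-allylic ether in the conformer with C6–H eclipsing the alkene (allylic 1,3-strain), anti to the dioxolane C–C bond and on the side of the C6–O bond, which fixes C3 and C5 relative to C6.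

Step 3
Reactants: 5 (R)-4-[2,2-dibromo-3-(1,3-dioxan-2-ylmethyl)cyclopropyl]-2,2-dimethyl-1,3-dioxolane
Product: 7 (R)-4-[2-bromo-2-methyl-3-(1,3-dioxan-2-ylmethyl)cyclopropyl]-2,2-dimethyl-1,3-dioxolane (methyl cis to both side chains; bromine trans), via lithium carbenoid 6 (not isolated)
Conditions: n-BuLi (0.95 equiv), THF, −100 °C; then MeI, −100 to −78 °C
Reagents that add atoms: n-butyllithium, [Li]CCCC (lithium of 6); iodomethane, CI
Why: Bromine–lithium exchange under equilibrating conditions should give the carbenoid with lithium cis to the side chains (chelated by the dioxolane oxygen, bromine in the less hindered position), and alkylation with retention then places the methyl group endo and leaves the exo bromide that the ring opening needs.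

Step 4
Reactants: 7 (R)-4-[2-bromo-2-methyl-3-(1,3-dioxan-2-ylmethyl)cyclopropyl]-2,2-dimethyl-1,3-dioxolane
Product: 8 1-[2-bromo-2-methyl-3-(1,3-dioxan-2-ylmethyl)cyclopropyl]ethane-1,2-diol (configuration of 7 retained)
Conditions: 60% aq. AcOH, rt
Reagents that add atoms: none
Why: Acetal hydrolysis, in which the terminal isopropylidene ketal should cleave much faster than the aldehyde-derived 1,3-dioxane, and no stereocentre is involved.

Step 5
Reactants: 8 1-[2-bromo-2-methyl-3-(1,3-dioxan-2-ylmethyl)cyclopropyl]ethane-1,2-diol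
Product: 10 2-[[2-bromo-2-methyl-3-(oxiran-2-yl)cyclopropyl]methyl]-1,3-dioxane (C6 configuration retained), via primary tosylate 9 (not isolated)
Conditions: NaH (2 equiv), N-tosylimidazole, THF, 0 °C to rt
Reagents that add atoms: N-tosylimidazole, Cc1ccc(cc1)S(=O)(=O)n1ccnc1 (tosyl group of 9)
Why: Selective sulfonylation of the primary hydroxyl followed by intramolecular Williamson displacement by the C6 alkoxide closes the epoxide without breaking the C6–O bond, so C6 keeps its configuration.

Step 6
Reactants: 10 2-[[2-bromo-2-methyl-3-(oxiran-2-yl)cyclopropyl]methyl]-1,3-dioxane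
Product: 11 1-[2-bromo-2-methyl-3-(1,3-dioxan-2-ylmethyl)cyclopropyl]prop-2-en-1-ol (C6 carbinol; configuration retained)
Conditions: Me3S+ I− (4 equiv), n-BuLi (3.8 equiv), THF, −10 °C; then 10, −10 °C to rt
Reagents that add atoms: trimethylsulfonium iodide, C[S+](C)C.[I-]
Why: Dimethylsulfonium methylide opens the terminal epoxide at CH2 and the resulting sulfonium salt loses dimethyl sulfide by ylide-mediated elimination (one-carbon homologation of an epoxide to an allylic alcohol); the preformed ylide leaves no free butyllithium to attack the cyclopropyl bromide.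

Step 7
Reactants: 11 1-[2-bromo-2-methyl-3-(1,3-dioxan-2-ylmethyl)cyclopropyl]prop-2-en-1-ol
Product: 12 methacrylate ester of 11
Conditions: methacryloyl chloride, Et3N, DMAP (cat.), CH2Cl2, 0 °C
Reagents that add atoms: methacryloyl chloride, CC(=C)C(Cl)=O
Why: DMAP-catalysed acylation of a secondary allylic alcohol, with no change at any stereocentre.

Step 8
Reactants: 12 methacrylate ester of 11
Product: 13 5-[2-bromo-2-methyl-3-(1,3-dioxan-2-ylmethyl)cyclopropyl]-3-methylfuran-2(5H)-one (butenolide; C7=C11; C6 configuration retained)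
Conditions: second-generation Grubbs catalyst (5 mol%), toluene, 80 °C
Reagents that add atoms: none
Why: Ring-closing metathesis of an allyl methacrylate to an α-methylbutenolide, driven by loss of ethylene; the two terminal alkenes are the only metathesis-active groups.

Step 9
Reactants: 13 5-[2-bromo-2-methyl-3-(1,3-dioxan-2-ylmethyl)cyclopropyl]-3-methylfuran-2(5H)-one
Product: 15 5-[2-bromo-2-methyl-3-(1,3-dioxan-2-ylmethyl)cyclopropyl]-3-methyl-4-vinyldihydrofuran-2(3H)-one (4-vinyl trans to the 5-cyclopropyl group; 3-methyl cis to 4-vinyl), via magnesium enolate 14 (not isolated)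
Conditions: CH2=CHMgBr, CuBr·SMe2 (20 mol%), THF, −78 to −40 °C; then 2,6-di-tert-butyl-4-methylphenol, −78 °C; aq. NH4Cl
Reagents that add atoms: vinylmagnesium bromide, C=C[Mg]Br
Why: Copper-catalysed conjugate addition should deliver the vinyl group (C8=C9) to C7 anti to the C6 substituent (trans lactone), and protonation of the enolate by a bulky acid from the face opposite the new vinyl group should give the kinetic C11 epimer with methyl cis to C8.

Step 10
Reactants: 15 5-[2-bromo-2-methyl-3-(1,3-dioxan-2-ylmethyl)cyclopropyl]-3-methyl-4-vinyldihydrofuran-2(3H)-one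
Product: 16 2-[2-bromo-2-methyl-3-(4-methyl-5-oxo-3-vinyltetrahydrofuran-2-yl)cyclopropyl]acetaldehyde (C1 aldehyde)
Conditions: 2 M aq. HCl, THF, rt
Reagents that add atoms: water, O
Why: Acid hydrolysis of the dioxane acetal unmasks the C1 aldehyde, while lactone, vinyl group and tertiary cyclopropyl bromide are inert and acid does not epimerise C11.

Step 11
Reactants: 16 2-[2-bromo-2-methyl-3-(4-methyl-5-oxo-3-vinyltetrahydrofuran-2-yl)cyclopropyl]acetaldehyde
Product: 17 5-[2-bromo-3-[(Z)-3-iodobut-2-enyl]-2-methylcyclopropyl]-3-methyl-4-vinyldihydrofuran-2(3H)-one (iodine on C10 cis to C2)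
Conditions: EtPPh3+ I−, n-BuLi, THF, rt; I2, −78 °C; NaN(SiMe3)2, −20 °C; then 16, −78 °C
Reagents that add atoms: ethyltriphenylphosphonium iodide, CC[P+](c1ccccc1)(c1ccccc1)c1ccccc1.[I-]; iodine, II
Why: Wittig iodo-olefination (Stork–Zhao type) with the α-iodoethylidene ylide should give the (Z)-2-iodoalk-2-ene under kinetic control at low temperature, where the aldehyde reacts much faster than the lactone α-centre is deprotonated.

Step 12
Reactants: 17 5-[2-bromo-3-[(Z)-3-iodobut-2-enyl]-2-methylcyclopropyl]-3-methyl-4-vinyldihydrofuran-2(3H)-one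
Product: 19 5-[2-bromo-3-[(Z)-3-iodobut-2-enyl]-2-methylcyclopropyl]-4-(2-hydroxyethyl)-3-methyldihydrofuran-2(3H)-one (C9 primary alcohol), via alkylborane 18 (not isolated)
Conditions: 9-BBN, THF, 0 °C to rt; then H2O2, aq. NaOAc, 0 °C
Reagents that add atoms: 9-borabicyclo[3.3.1]nonane, B1C2CCCC1CCC2 (boron of 18); hydrogen peroxide, OO
Why: Anti-Markovnikov hydroboration–oxidation, in which 9-BBN should react only with the monosubstituted alkene and not with the trisubstituted iodoalkene, and buffered peroxide spares the lactone.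

Step 13
Reactants: 19 5-[2-bromo-3-[(Z)-3-iodobut-2-enyl]-2-methylcyclopropyl]-4-(2-hydroxyethyl)-3-methyldihydrofuran-2(3H)-one
Product: 20 2-[2-[2-bromo-3-[(Z)-3-iodobut-2-enyl]-2-methylcyclopropyl]-4-methyl-5-oxotetrahydrofuran-3-yl]acetaldehyde (C9 aldehyde)
Conditions: Dess–Martin periodinane, CH2Cl2, rt
Reagents that add atoms: none
Why: Dess–Martin oxidation of a primary alcohol under neutral conditions, which leaves the epimerisable C11 centre and the iodoalkene untouched.

Step 14
Reactants: 20 2-[2-[2-bromo-3-[(Z)-3-iodobut-2-enyl]-2-methylcyclopropyl]-4-methyl-5-oxotetrahydrofuran-3-yl]acetaldehyde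
Product: 21 nine-membered allylic alcohol (bicyclo[7.1.0]decene with C9–OH as both epimers; (Z)-C1=C10 bearing the C10 methyl; C3–C5 bromo(methyl)cyclopropane; trans C6–C7 γ-lactone)
Conditions: CrCl2 (10 equiv), NiCl2 (1 mol%), DMSO, rt, slow addition, 0.002 M
Reagents that add atoms: none
Why: Intramolecular Nozaki–Hiyama–Kishi reaction, in which the alkenylchromium species adds chemoselectively to the aldehyde with retention of alkene geometry and the cis cyclopropane and Z alkene act as turn elements; the C9 epimers converge in step 15.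

Step 15
Reactants: 21 nine-membered allylic alcohol
Product: 22 nine-membered enone (C9 ketone conjugated with (Z)-C1=C10; exo-bromo-endo-methylcyclopropane at C3–C5; trans C6–C7 γ-lactone with C11 methyl cis to C8)
Conditions: Dess–Martin periodinane, CH2Cl2, 0 °C to rt
Reagents that add atoms: none
Why: Dess–Martin oxidation of the allylic alcohol removes the C9 mixture and turns C1=C10 into an electron-poor enone that cannot take part in the cationic step that follows.

Step 16
Reactants: 22 nine-membered enone
Product: 23 3-acetoxy-9-oxogermacra-1(10)Z,4E-dien-12,6-olide (ten-membered ring; C3, C6, C7, C11 configured as in the target)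
Conditions: AgOAc (3 equiv), AcOH, 60 °C, dark
Reagents that add atoms: silver acetate, CC(=O)[O-].[Ag+]
Why: Silver ion abstracts the exo bromide from C4 while the C3–C5 bond opens in the orbital-symmetry-allowed disrotatory sense in which the ring bonds trans to the leaving group (C3–C2 and C5–C6) rotate outward, so the developing 2-methylallyl cation (C3–C4–C5) has the E (W-type) geometry and is captured by acetate at C3 as the σ-bond breaks. The closest known reaction type is the silver-assisted solvolytic ring expansion of exo-halobicyclo[n.1.0]alkanes to trans-2-substituted cycloalk-2-enyl ethers and esters. No ring is closed: cleavage of the zero-bridge bond C3–C5 merges the three- and nine-membered rings into the ten-membered ring, a one-atom expansion that inserts C4 between C3 and C5. The new stereocentre C3 is set by backside capture (acetate enters anti to the departing C3–C5 bond, on the peripheral face from which bromide leaves), so it follows from the cyclopropane configuration fixed in step 2, and the E geometry of C4=C5 follows from the exo position of bromine fixed in step 3. The step needs capture at C3 and not at C5, which the inductively deactivating and hindering C6 acyloxy group next to C5 should secure, and it needs C1=C10 not to intervene across the ring, which its conjugation with the C9 ketone should secure.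

Step 17
Reactants: 23 3-acetoxy-9-oxogermacra-1(10)Z,4E-dien-12,6-olide
Product: 24 3-acetoxy-9-hydroxygermacra-1(10)Z,4E-dien-12,6-olide (C9 carbinol with the configuration of the target; other centres unchanged)
Conditions: (S)-2-methyl-CBS-oxazaborolidine (20 mol%), catecholborane, toluene, −78 °C
Reagents that add atoms: none
Why: Corey–Bakshi–Shibata reduction, in which the α-methylalkenyl group acts as the large substituent so the (S)-catalyst should deliver hydride to give the 9R alcohol with 1,2-selectivity, leaving lactone and acetate alone.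

Step 18
Reactants: 24 3-acetoxy-9-hydroxygermacra-1(10)Z,4E-dien-12,6-olide
Product: 25 9-O-deacetyl target (3-acetoxy-1,10-epoxy-9-hydroxygermacr-4E-en-12,6-olide; cis epoxide; all centres as in the target)
Conditions: mCPBA, CH2Cl2, 0 °C
Reagents that add atoms: 3-chloroperoxybenzoic acid, OOC(=O)c1cccc(Cl)c1
Why: Hydroxyl-guided peracid epoxidation, in which the Z alkene holds C9–H in the alkene plane (allylic 1,3-strain) so oxygen should be delivered syn to the C9 hydroxyl and anti to C8 (the trans epoxy alcohol typical of medium rings), while C4=C5, flanked by two acyloxy groups, is deactivated.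

Step 19
Reactants: 25 9-O-deacetyl target
Product: 26 target CNP0250285.3, (1R,3S,4E,6S,7S,9R,10R,11R)-3,9-diacetoxy-1,10-epoxygermacr-4-en-12,6-olide
Conditions: Ac2O, pyridine, DMAP (cat.), CH2Cl2, rt
Reagents that add atoms: acetic anhydride, CC(=O)OC(C)=O
Why: DMAP-catalysed acetylation of the secondary C9 alcohol under mild conditions that should not open the epoxide or epimerise C11.

**Compound list**
1 | (S)-2,2-dimethyl-1,3-dioxolane-4-carbaldehyde | O=C[C@@H]1COC(C)(C)O1 | starting material
2 | [2-(1,3-dioxan-2-yl)ethyl]triphenylphosphonium bromide | [Br-].C1COC(CC[P+](c2ccccc2)(c2ccccc2)c2ccccc2)OC1 | starting material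
3 | [2-(1,3-dioxan-2-yl)ethylidene]triphenylphosphorane (ylide from 2; not isolated) | C1COC(CC=P(c2ccccc2)(c2ccccc2)c2ccccc2)OC1 | intermediate
4 | (R)-4-[(Z)-3-(1,3-dioxan-2-yl)prop-1-enyl]-2,2-dimethyl-1,3-dioxolane | O1CCCOC1C/C=C\[C@@H]2COC(C)(C)O2 | intermediate
5 | (R)-4-[2,2-dibromo-3-(1,3-dioxan-2-ylmethyl)cyclopropyl]-2,2-dimethyl-1,3-dioxolane (side chains cis) | O1CCCOC1C[C@@H]2C(Br)(Br)[C@@H]2[C@@H]3COC(C)(C)O3 | intermediate
6 | lithium carbenoid of 5 (lithium cis to both side chains; bromine trans; not isolated) | O1CCCOC1C[C@@H]2[C@@]([Li])(Br)[C@@H]2[C@@H]3COC(C)(C)O3 | intermediate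
7 | (R)-4-[2-bromo-2-methyl-3-(1,3-dioxan-2-ylmethyl)cyclopropyl]-2,2-dimethyl-1,3-dioxolane (methyl cis to both side chains; bromine trans) | O1CCCOC1C[C@@H]2[C@@](C)(Br)[C@@H]2[C@@H]3COC(C)(C)O3 | intermediate
8 | 1-[2-bromo-2-methyl-3-(1,3-dioxan-2-ylmethyl)cyclopropyl]ethane-1,2-diol | O1CCCOC1C[C@@H]2[C@@](C)(Br)[C@@H]2[C@@H](O)CO | intermediate
9 | primary 4-methylbenzenesulfonate of diol 8 (not isolated) | O1CCCOC1C[C@@H]2[C@@](C)(Br)[C@@H]2[C@@H](O)COS(=O)(=O)c3ccc(C)cc3 | intermediate
10 | 2-[[2-bromo-2-methyl-3-(oxiran-2-yl)cyclopropyl]methyl]-1,3-dioxane | O1CCCOC1C[C@@H]2[C@@](C)(Br)[C@@H]2[C@@H]3CO3 | intermediate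
11 | 1-[2-bromo-2-methyl-3-(1,3-dioxan-2-ylmethyl)cyclopropyl]prop-2-en-1-ol | O1CCCOC1C[C@@H]2[C@@](C)(Br)[C@@H]2[C@@H](O)C=C | intermediate
12 | methacrylate ester of 11 | O1CCCOC1C[C@@H]2[C@@](C)(Br)[C@@H]2[C@@H](OC(=O)C(C)=C)C=C | intermediate
13 | 5-[2-bromo-2-methyl-3-(1,3-dioxan-2-ylmethyl)cyclopropyl]-3-methylfuran-2(5H)-one | O1CCCOC1C[C@@H]2[C@@](C)(Br)[C@@H]2[C@H]3OC(=O)C(C)=C3 | intermediate
14 | bromomagnesium enolate formed by vinyl addition to 13 (not isolated) | O1CCCOC1C[C@@H]2[C@@](C)(Br)[C@@H]2[C@H]3OC(O[Mg]Br)=C(C)[C@@H]3C=C | intermediate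
15 | 5-[2-bromo-2-methyl-3-(1,3-dioxan-2-ylmethyl)cyclopropyl]-3-methyl-4-vinyldihydrofuran-2(3H)-one (4-vinyl trans to 5-cyclopropyl; 3-methyl cis to 4-vinyl) | O1CCCOC1C[C@@H]2[C@@](C)(Br)[C@@H]2[C@H]3OC(=O)[C@H](C)[C@@H]3C=C | intermediate
16 | 2-[2-bromo-2-methyl-3-(4-methyl-5-oxo-3-vinyltetrahydrofuran-2-yl)cyclopropyl]acetaldehyde | O=CC[C@@H]1[C@@](C)(Br)[C@@H]1[C@H]2OC(=O)[C@H](C)[C@@H]2C=C | intermediate
17 | 5-[2-bromo-3-[(Z)-3-iodobut-2-enyl]-2-methylcyclopropyl]-3-methyl-4-vinyldihydrofuran-2(3H)-one | I/C(C)=C\C[C@@H]1[C@@](C)(Br)[C@@H]1[C@H]2OC(=O)[C@H](C)[C@@H]2C=C | intermediate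
18 | B-alkyl-9-borabicyclo[3.3.1]nonane adduct of 17 (boron on C9; not isolated) | I/C(C)=C\C[C@@H]1[C@@](C)(Br)[C@@H]1[C@H]2OC(=O)[C@H](C)[C@@H]2CCB3C4CCCC3CCC4 | intermediate
19 | 5-[2-bromo-3-[(Z)-3-iodobut-2-enyl]-2-methylcyclopropyl]-4-(2-hydroxyethyl)-3-methyldihydrofuran-2(3H)-one | I/C(C)=C\C[C@@H]1[C@@](C)(Br)[C@@H]1[C@H]2OC(=O)[C@H](C)[C@@H]2CCO | intermediate
20 | 2-[2-[2-bromo-3-[(Z)-3-iodobut-2-enyl]-2-methylcyclopropyl]-4-methyl-5-oxotetrahydrofuran-3-yl]acetaldehyde | I/C(C)=C\C[C@@H]1[C@@](C)(Br)[C@@H]1[C@H]2OC(=O)[C@H](C)[C@@H]2CC=O | intermediate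
21 | nine-membered allylic alcohol (bicyclo[7.1.0]decene fused to the lactone; C9 epimers) | OC1/C(C)=C\C[C@@H]2[C@@](C)(Br)[C@@H]2[C@H]3OC(=O)[C@H](C)[C@@H]3C1 | intermediate
22 | nine-membered enone (C9 ketone; (Z)-C1=C10; exo-bromo-endo-methylcyclopropane at C3–C5; trans C6–C7 lactone) | O=C1/C(C)=C\C[C@@H]2[C@@](C)(Br)[C@@H]2[C@H]3OC(=O)[C@H](C)[C@@H]3C1 | intermediate
23 | 3-acetoxy-9-oxogermacra-1(10)Z,4E-dien-12,6-olide | CC(=O)O[C@H]1C/C=C(C)\C(=O)C[C@@H]2[C@@H](/C=C/1C)OC(=O)[C@@H]2C | intermediate
24 | 3-acetoxy-9-hydroxygermacra-1(10)Z,4E-dien-12,6-olide (C9 as in the target) | CC(=O)O[C@H]1C/C=C(C)\[C@H](O)C[C@@H]2[C@@H](/C=C/1C)OC(=O)[C@@H]2C | intermediate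
25 | 9-O-deacetyl target (3-acetoxy-1,10-epoxy-9-hydroxygermacr-4E-en-12,6-olide) | CC(=O)O[C@H]1C[C@H]2O[C@@]2(C)[C@H](O)C[C@@H]2[C@@H](/C=C/1C)OC(=O)[C@@H]2C | intermediate
26 | CNP0250285.3, (1R,3S,4E,6S,7S,9R,10R,11R)-3,9-diacetoxy-1,10-epoxygermacr-4-en-12,6-olide | CC(=O)O[C@H]1C[C@H]2O[C@@]2(C)[C@H](OC(C)=O)C[C@@H]2[C@@H](/C=C/1C)OC(=O)[C@@H]2C | target

**Count**
Total steps: 19. Longest linear sequence: 19 steps (from 1).

**Steps most likely to fail**

Step 16 (key ring expansion). The allyl cation may outlive acetate capture, so that acetate enters at C5, a proton is lost, or the lactone or enone interferes. Fallback, from 22: heating without silver (toluene, 2,6-lutidine, 130 °C, sealed tube) should cause the same disrotatory opening with ion-pair return to the ring-expanded allylic bromide F3. Pd(PPh3)4 with Bu4NOAc in THF should then give 23 by Tsuji–Trost substitution with net retention at the less hindered terminus C3; any C5 bromide converges through the same π-allyl palladium complex. The route is rejoined at 23.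

Step 14 (nine-membered ring closure). Intermolecular coupling and oligomerisation may outrun closure of the strained ring. Fallback, from 20: AgOAc in AcOH opens the cyclopropane at the open-chain stage, by the same stereoelectronic rules, to the open-chain (E)-allylic acetate F1. An intramolecular Nozaki–Hiyama–Kishi reaction (CrCl2, NiCl2, DMSO, high dilution) then closes the ten-membered ring directly to the C9 allylic alcohols F2, and Dess–Martin oxidation gives 23. This gives up the ring expansion and rejoins the route at 23.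

Step 18 (epoxidation). Oxygen may be delivered to the wrong face of C1=C10. Fallback, from 24: NBS in aqueous THF forms the bromonium ion on the face the peracid prefers and water opens it at C10 from the other face, giving the bromohydrin F4. K2CO3 in acetone then closes the epoxide on the face opposite to that reached by the peracid, giving 25.

**Further compounds**
F1 | step 14 | open-chain (E)-allylic acetate: 2-[2-[(1E,3S)-3-acetoxy-6-iodo-2-methylhepta-1,5Z-dienyl]-4-methyl-5-oxotetrahydrofuran-3-yl]acetaldehyde (C3 acetate; C4=C5 E; C9 aldehyde) | I/C(C)=C\C[C@H](OC(C)=O)/C(C)=C/[C@H]1OC(=O)[C@H](C)[C@@H]1CC=O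
F2 | step 14 | 3-acetoxy-9-hydroxygermacra-1(10)Z,4E-dien-12,6-olide as C9 epimers | CC(=O)O[C@H]1C/C=C(C)\C(O)C[C@@H]2[C@@H](/C=C/1C)OC(=O)[C@@H]2C
F3 | step 16 | 3-bromo-9-oxogermacra-1(10)Z,4E-dien-12,6-olide (ring-expanded allylic bromide) | Br[C@H]1C/C=C(C)\C(=O)C[C@@H]2[C@@H](/C=C/1C)OC(=O)[C@@H]2C
F4 | step 18 | bromohydrin: 3-acetoxy-1-bromo-9,10-dihydroxygermacr-4E-en-12,6-olide | CC(=O)O[C@H]1C[C@H](Br)[C@@](C)(O)[C@H](O)C[C@@H]2[C@@H](/C=C/1C)OC(=O)[C@@H]2C
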